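**Strategy.** Ring B is cut at C7–C8 (ketone to α-carbon) and at the ring fusion C5–C10. With a latent C1=C2 alkene, the C7 ketone of the decalin is a δ,ε-unsaturated ketone, the signature of an oxy-Cope product that spans rings A and B. The precursor is therefore monocyclic: a 4,4-disubstituted cyclohexenone 22 (future C2–C7) carrying a cis-alkenyl arm that ends in a 2-bromoalkene. Bromine–lithium exchange and 1,2-addition close C7–C8; the resulting cis-fused alkoxide rearranges by a boat-like anionic oxy-Cope shift that forms C5–C10, breaks C7–C2 and turns the old ring into ring A, relaying the C2 configuration to C10.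

Key step: step 14

Remarks and assumptions
- Locants follow halimane numbering: ring A = C1–C5 and C10; ring B = C5–C10; C18 = CH2OAc and C19 = CH3 on C4; C17 = CH3 on C8; C20 = CH3 on C9; side chain C11–C15 (C15 = CO2H) with C16 = CH3 on C13. The target is (4R,8R,9S,10S,13R).
- Assumption: the chiral-enamine alkylation of step 5 is run in the solvent/additive regime that gives the 2R keto ester 9; the facial sense of this alkylation is switchable by the medium.
- Assumption: the (2S,5S) auxiliary 16 exposes the diene face that leads to the (1R,5R) ring of 22; if the sense is opposite, its enantiomer is used.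
- Assumption: both enantiomers of methyl hydrogen 3-methylglutarate are catalogue compounds; 6 is liberated from its commercial hydrochloride.

**Step 1**
Reactants: 1 (S)-5-methoxy-3-methyl-5-oxopentanoic acid
Product: 2 1-tert-butyl 5-methyl (R)-3-methylpentanedioate
Conditions: t-BuOC(=NH)CCl3, BF3·OEt2 (cat.), CH2Cl2–cyclohexane, 25 °C
Reagents that add atoms: tert-butyl 2,2,2-trichloroacetimidate CC(C)(C)OC(=N)C(Cl)(Cl)Cl
Why: Acid-catalysed O-alkylation of the free acid by the imidate (tert-butyl ester formation) should leave the methyl ester and the β-stereocentre untouched.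

**Step 2**
Reactants: 2 1-tert-butyl 5-methyl (R)-3-methylpentanedioate
Product: 3 tert-butyl (R)-5-hydroxy-3-methylpentanoate
Conditions: LiBH4, THF, 0 → 25 °C
Reagents that add atoms: none
Why: Chemoselective ester reduction; LiBH4 should reduce the methyl ester while the hindered tert-butyl ester is inert.

**Step 3**
Reactants: 3 tert-butyl (R)-5-hydroxy-3-methylpentanoate
Product: 4 tert-butyl (S)-5-iodo-3-methylpentanoate
Conditions: I2, PPh3, imidazole, CH2Cl2, 0 °C
Reagents that add atoms: iodine II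
Why: Appel-type iodination of the primary alcohol by SN2 at an achiral CH2 (the descriptor changes only by priority).

**Step 4**
Reactants: 5 methyl 2-methyl-3-oxobutanoate; 6 D-valine tert-butyl ester
Product: 7 tert-butyl N-[(2Z)-4-methoxy-3-methyl-4-oxobut-2-en-2-yl]-D-valinate
Conditions: BF3·OEt2 (cat.), benzene, reflux, azeotropic removal of water
Reagents that add atoms: none
Why: Acid-catalysed condensation of the β-keto ester with the primary amine should give the hydrogen-bonded Z-enamino ester (enamine formation).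

**Step 5**
Reactants: 7 tert-butyl N-[(2Z)-4-methoxy-3-methyl-4-oxobut-2-en-2-yl]-D-valinate; 4 tert-butyl (S)-5-iodo-3-methylpentanoate
Product: 9 7-tert-butyl 1-methyl (2R,5R)-2-acetyl-2,5-dimethylheptanedioate, via ketimine 8 (not isolated)
Conditions: LiN(i-Pr)2, toluene, −78 °C; hexamethylphosphoramide; 4, −78 → −40 °C; then 10% aq. citric acid, 25 °C
Reagents that add atoms: water O
Why: Asymmetric alkylation of a lithiated chiral enamine: the chelated valine ester shields one face of the aza-enolate, so iodide 4 should enter from the other face and set the quaternary centre C9; mild acid then hydrolyses the ketimine.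

**Step 6**
Reactants: 9 7-tert-butyl 1-methyl (2R,5R)-2-acetyl-2,5-dimethylheptanedioate
Product: 10 7-tert-butyl 1-methyl (2S,5R)-2-(1-bromoethenyl)-2,5-dimethylheptanedioate
Conditions: P(OPh)3, Br2, Et3N, CH2Cl2, −60 → 40 °C
Reagents that add atoms: bromine BrBr
Why: Ketone-to-vinyl-bromide conversion with the phosphite–bromine adduct; the ketone can enolise only toward CH3, so the 2-bromo-1-alkene should result.

**Step 7**
Reactants: 10 7-tert-butyl 1-methyl (2S,5R)-2-(1-bromoethenyl)-2,5-dimethylheptanedioate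
Product: 11 tert-butyl (3R,6S)-6-(1-bromoethenyl)-6-formyl-3-methylheptanoate
Conditions: i-Bu2AlH (1.1 equiv), toluene, −78 °C; aq. potassium sodium tartrate
Reagents that add atoms: none
Why: Partial ester reduction: the aluminium hemiacetal of the neopentyl-type methyl ester should persist until work-up, and the tert-butyl ester should not react at −78 °C.

**Step 8**
Reactants: 11 tert-butyl (3R,6S)-6-(1-bromoethenyl)-6-formyl-3-methylheptanoate; 12 (2-carboxyethyl)triphenylphosphonium bromide
Product: 13 (3Z,5S,8R)-5-(1-bromoethenyl)-10-tert-butoxy-5,8-dimethyl-10-oxodec-3-enoic acid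
Conditions: NaN(SiMe3)2 (2.1 equiv), THF, −78 → 25 °C; cold 1 M HCl
Reagents that add atoms: none
Why: Wittig olefination with the unstabilised carboxylate ylide under salt-free conditions should give the cis C1=C10 alkene, the geometry that later allows ring closure.

**Step 9**
Reactants: 13 (3Z,5S,8R)-5-(1-bromoethenyl)-10-tert-butoxy-5,8-dimethyl-10-oxodec-3-enoic acid
Product: 14 tert-butyl (3R,6S,7Z)-6-(1-bromoethenyl)-10-[methoxy(methyl)amino]-3,6-dimethyl-10-oxodec-7-enoate
Conditions: MeNH(OMe)·HCl, N-(3-dimethylaminopropyl)-N′-ethylcarbodiimide hydrochloride, 1-hydroxybenzotriazole (cat.), N-methylmorpholine, CH2Cl2, 0 → 25 °C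
Reagents that add atoms: N,O-dimethylhydroxylamine hydrochloride CNOC.Cl
Why: Carbodiimide amide coupling under weakly basic conditions that should not move the β,γ-alkene into conjugation.

**Step 10**
Reactants: 14 tert-butyl (3R,6S,7Z)-6-(1-bromoethenyl)-10-[methoxy(methyl)amino]-3,6-dimethyl-10-oxodec-7-enoate
Product: 15 tert-butyl (3R,6S,7Z)-6-(1-bromoethenyl)-3,6-dimethyl-10-oxododec-7-en-11-ynoate
Conditions: HC≡CMgBr, THF, −20 → 0 °C; aq. NH4Cl
Reagents that add atoms: ethynylmagnesium bromide C#C[Mg]Br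
Why: Acyl substitution of the N-methoxy-N-methylamide; the chelated tetrahedral magnesium adduct should stop the addition at the ketone.

**Step 11**
Reactants: 15 tert-butyl (3R,6S,7Z)-6-(1-bromoethenyl)-3,6-dimethyl-10-oxododec-7-en-11-ynoate; 16 (2S,5S)-2,5-diphenylpyrrolidine
Product: 17 tert-butyl (3R,6S,7Z,11E)-6-(1-bromoethenyl)-12-[(2S,5S)-2,5-diphenylpyrrolidin-1-yl]-3,6-dimethyl-10-oxododeca-7,11-dienoate
Conditions: CH2Cl2, 25 °C
Reagents that add atoms: none
Why: Aza-Michael addition of the secondary amine to the terminal ynone should give the E-vinylogous amide and installs the chiral auxiliary.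

**Step 12**
Reactants: 17 tert-butyl (3R,6S,7Z,11E)-6-(1-bromoethenyl)-12-[(2S,5S)-2,5-diphenylpyrrolidin-1-yl]-3,6-dimethyl-10-oxododeca-7,11-dienoate; 18 methacrolein
Product: 20 tert-butyl (3R,6S,7Z)-6-(1-bromoethenyl)-8-{2-[(tert-butyldimethylsilyl)oxy]-4-[(2S,5S)-2,5-diphenylpyrrolidin-1-yl]-5-formyl-5-methylcyclohex-2-en-1-yl}-3,6-dimethyloct-7-enoate (all-cis ring), via aminosilyloxy triene 19 (not isolated)
Conditions: KN(SiMe3)2, t-BuMe2SiCl, THF, −78 °C; then 18, toluene, −20 → 25 °C
Reagents that add atoms: tert-butyldimethylsilyl chloride CC(C)(C)[Si](C)(C)Cl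
Why: Diels–Alder reaction of the 1-amino-3-silyloxy diene with methacrolein: the amino terminus C5 bonds to the quaternary carbon C4 and C2 to C3, the formyl group lies endo so that formyl, amine and the C2 arm end up cis, and the C2-symmetric pyrrolidine blocks one diene face, which should set C4 and C2 together; the cis C1=C10 alkene cannot reach an s-cis diene and stays out.

**Step 13**
Reactants: 20 the all-cis cycloadduct of step 12
Product: 22 tert-butyl (3R,6S,7Z)-6-(1-bromoethenyl)-8-[(1R,5R)-5-(hydroxymethyl)-5-methyl-2-oxocyclohex-3-en-1-yl]-3,6-dimethyloct-7-enoate, via primary alcohol 21 (not isolated)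
Conditions: NaBH4, MeOH–THF, −20 °C; then 10% aq. HF, MeCN, 0 °C
Reagents that add atoms: none
Why: Hydride reduction of the neopentyl aldehyde, then acid hydrolysis of the silyl enol ether and E1cB loss of the protonated amine should unveil the enone; the C2 centre is enolisable, so 22 is kept cold and used at once.

**Step 14 (key step)**
Reactants: 22 tert-butyl (3R,6S,7Z)-6-(1-bromoethenyl)-8-[(1R,5R)-5-(hydroxymethyl)-5-methyl-2-oxocyclohex-3-en-1-yl]-3,6-dimethyloct-7-enoate
Product: 26 tert-butyl 7,18-bis(trimethylsilyloxy)halima-1,6,8(17)-trien-15-oate (5-H and 10-H cis), via vinyllithium 23 (not isolated), via bicyclic dialkoxide 24 (not isolated), via dienolate 25 (not isolated)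
Conditions: t-BuLi (3.1 equiv), THF–pentane, −95 → −78 °C; KOt-Bu, 18-crown-6, −78 → 25 °C; Me3SiCl, Et3N, −78 °C
Reagents that add atoms: chlorotrimethylsilane C[Si](C)(C)Cl
Why: After deprotonation of the alcohol, Br/Li exchange gives vinyllithium 23, which adds 1,2 to the C7 carbonyl in a 6-exo-trig closure of a temporary ring (C7, C8, C9, C10, C1, C2); exchange to the potassium alkoxide then triggers an anionic oxy-Cope [3,3] shift of the 1,5-diene C5=C6–C7(O−)–C2–C1=C10. The closest known reaction type is the tandem alkenyllithium addition/anionic oxy-Cope rearrangement of β,γ-unsaturated ketones. The shift closes ring A at C5–C10 through a boat-like, twistane-shaped six-centre transition state, and cleavage of C7–C2 leaves the new C7–C8 bond inside ring B, so both rings of the decalin should arise from one monocycle. C10 is set by suprafacial chirality transfer from C2 (the new bond forms on the alkene face that carries the old ring), C5 becomes cis to H10 and is erased in step 15, and C4 and C9 pass through unchanged. The step needs carbonyl addition instead of enolisation at the acidic C2–H, a cis ring fusion and the correct diene: the six-membered intramolecular addition should outrun proton transfer, the cis C1=C10 alkene with the arm on the carbonyl face enforces cis fusion (a trans-fused alkoxide cannot reach the boat), and the exocyclic C8=C17 alkene could rearrange only through a cyclobutane. The enolate forms regiospecifically toward C6 and is trapped as silyl enol ether 26.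

**Step 15**
Reactants: 26 tert-butyl 7,18-bis(trimethylsilyloxy)halima-1,6,8(17)-trien-15-oate
Product: 27 tert-butyl (4R,9S,10S,13R)-18-hydroxy-7-oxohalima-1,5,8(17)-trien-15-oate
Conditions: Pd(OAc)2 (1.1 equiv), MeCN, 25 °C; aq. citric acid work-up
Reagents that add atoms: none
Why: Saegusa–Ito oxidation: divalent palladium adds at C6 of the silyl enol ether and syn β-hydride elimination of H5 should give the C5=C6 enone regiospecifically; the primary silyl ether falls off on work-up.

**Step 16**
Reactants: 27 tert-butyl (4R,9S,10S,13R)-18-hydroxy-7-oxohalima-1,5,8(17)-trien-15-oate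
Product: 28 tert-butyl (4R,8R,9S,10S,13R)-18-hydroxy-7-oxohalim-5-en-15-oate
Conditions: H2 (1 atm), RhCl(PPh3)3 (10 mol%), benzene–EtOH, 25 °C
Reagents that add atoms: none
Why: Homogeneous hydrogenation should saturate the disubstituted C1=C2 and the 1,1-disubstituted C8=C17 alkenes but not the hindered trisubstituted enone; hydrogen reaches C8 from the α face, anti to the axial C20 methyl on C9, which sets 8R.

**Step 17**
Reactants: 28 tert-butyl (4R,8R,9S,10S,13R)-18-hydroxy-7-oxohalim-5-en-15-oate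
Product: 29 tert-butyl (4R,8R,9S,10S,13R)-18-acetoxy-7-oxohalim-5-en-15-oate
Conditions: Ac2O, pyridine, 4-(dimethylamino)pyridine (cat.), CH2Cl2, 0 °C
Reagents that add atoms: acetic anhydride CC(=O)OC(C)=O
Why: Nucleophile-catalysed acylation of the primary neopentyl alcohol under conditions too mild to epimerise C8.

**Step 18**
Reactants: 29 tert-butyl (4R,8R,9S,10S,13R)-18-acetoxy-7-oxohalim-5-en-15-oate
Product: 30 (4R,8R,9S,10S,13R)-18-acetoxy-7-oxohalim-5-en-15-oic acid (CNP0210381.1)
Conditions: CF3CO2H–CH2Cl2 (1:4), 0 °C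
Reagents that add atoms: none
Why: Acidolysis of the tert-butyl ester through the tert-butyl cation should leave the acetate and the enone untouched.

**Compound list**
1 | (S)-5-methoxy-3-methyl-5-oxopentanoic acid | COC(=O)C[C@@H](C)CC(=O)O | starting material
2 | 1-tert-butyl 5-methyl (R)-3-methylpentanedioate | COC(=O)C[C@@H](C)CC(=O)OC(C)(C)C | intermediate
3 | tert-butyl (R)-5-hydroxy-3-methylpentanoate | OCC[C@@H](C)CC(=O)OC(C)(C)C | intermediate
4 | tert-butyl (S)-5-iodo-3-methylpentanoate | ICC[C@@H](C)CC(=O)OC(C)(C)C | intermediate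
5 | methyl 2-methyl-3-oxobutanoate | COC(=O)C(C)C(C)=O | starting material
6 | D-valine tert-butyl ester | CC(C)[C@@H](N)C(=O)OC(C)(C)C | starting material
7 | tert-butyl N-[(2Z)-4-methoxy-3-methyl-4-oxobut-2-en-2-yl]-D-valinate | COC(=O)C(/C)=C(/C)N[C@H](C(C)C)C(=O)OC(C)(C)C | intermediate
8 | ketimine of 9 with D-valine tert-butyl ester (not isolated) | CC(=N[C@H](C(C)C)C(=O)OC(C)(C)C)[C@@](C(=O)OC)(C)CC[C@@H](C)CC(=O)OC(C)(C)C | intermediate
9 | 7-tert-butyl 1-methyl (2R,5R)-2-acetyl-2,5-dimethylheptanedioate | CC(=O)[C@@](C(=O)OC)(C)CC[C@@H](C)CC(=O)OC(C)(C)C | intermediate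
10 | 7-tert-butyl 1-methyl (2S,5R)-2-(1-bromoethenyl)-2,5-dimethylheptanedioate | C=C(Br)[C@@](C(=O)OC)(C)CC[C@@H](C)CC(=O)OC(C)(C)C | intermediate
11 | tert-butyl (3R,6S)-6-(1-bromoethenyl)-6-formyl-3-methylheptanoate | C=C(Br)[C@@](C=O)(C)CC[C@@H](C)CC(=O)OC(C)(C)C | intermediate
12 | (2-carboxyethyl)triphenylphosphonium bromide | OC(=O)CC[P+](c1ccccc1)(c1ccccc1)c1ccccc1.[Br-] | starting material
13 | (3Z,5S,8R)-5-(1-bromoethenyl)-10-tert-butoxy-5,8-dimethyl-10-oxodec-3-enoic acid | OC(=O)C/C=C\[C@](C)(CC[C@@H](C)CC(=O)OC(C)(C)C)C(Br)=C | intermediate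
14 | tert-butyl (3R,6S,7Z)-6-(1-bromoethenyl)-10-[methoxy(methyl)amino]-3,6-dimethyl-10-oxodec-7-enoate | CON(C)C(=O)C/C=C\[C@](C)(CC[C@@H](C)CC(=O)OC(C)(C)C)C(Br)=C | intermediate
15 | tert-butyl (3R,6S,7Z)-6-(1-bromoethenyl)-3,6-dimethyl-10-oxododec-7-en-11-ynoate | C#CC(=O)C/C=C\[C@](C)(CC[C@@H](C)CC(=O)OC(C)(C)C)C(Br)=C | intermediate
16 | (2S,5S)-2,5-diphenylpyrrolidine | N1[C@H](c2ccccc2)CC[C@H]1c1ccccc1 | starting material
17 | tert-butyl (3R,6S,7Z,11E)-6-(1-bromoethenyl)-12-[(2S,5S)-2,5-diphenylpyrrolidin-1-yl]-3,6-dimethyl-10-oxododeca-7,11-dienoate | O=C(/C=C/N1[C@H](c2ccccc2)CC[C@H]1c1ccccc1)C/C=C\[C@](C)(CC[C@@H](C)CC(=O)OC(C)(C)C)C(Br)=C | intermediate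
18 | methacrolein (2-methylprop-2-enal) | CC(=C)C=O | starting material
19 | tert-butyl (3R,6S,7Z,9Z,11E)-6-(1-bromoethenyl)-10-[(tert-butyldimethylsilyl)oxy]-12-[(2S,5S)-2,5-diphenylpyrrolidin-1-yl]-3,6-dimethyldodeca-7,9,11-trienoate (not isolated) | C=C(Br)[C@@](C)(CC[C@@H](C)CC(=O)OC(C)(C)C)/C=C\C=C(O[Si](C)(C)C(C)(C)C)\C=C\N1[C@H](c2ccccc2)CC[C@H]1c1ccccc1 | intermediate
20 | all-cis cycloadduct: 5-formyl-5-methyl-4-(diphenylpyrrolidinyl)-2-silyloxycyclohex-2-enyl on C8 of the oct-7-enoate arm | O=C[C@]1(C)C[C@H](/C=C\[C@](C)(CC[C@@H](C)CC(=O)OC(C)(C)C)C(Br)=C)C(O[Si](C)(C)C(C)(C)C)=C[C@@H]1N1[C@H](c2ccccc2)CC[C@H]1c1ccccc1 | intermediate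
21 | primary alcohol from 20 (5-hydroxymethyl in place of 5-formyl; not isolated) | OC[C@]1(C)C[C@H](/C=C\[C@](C)(CC[C@@H](C)CC(=O)OC(C)(C)C)C(Br)=C)C(O[Si](C)(C)C(C)(C)C)=C[C@@H]1N1[C@H](c2ccccc2)CC[C@H]1c1ccccc1 | intermediate
22 | tert-butyl (3R,6S,7Z)-6-(1-bromoethenyl)-8-[(1R,5R)-5-(hydroxymethyl)-5-methyl-2-oxocyclohex-3-en-1-yl]-3,6-dimethyloct-7-enoate | O=C1C=C[C@@](CO)(C)C[C@@H]1/C=C\[C@](C)(CC[C@@H](C)CC(=O)OC(C)(C)C)C(Br)=C | intermediate
23 | vinyllithium lithium alkoxide from 22 (not isolated) | O=C1C=C[C@@](C[O-])(C)C[C@@H]1/C=C\[C@](C)(CC[C@@H](C)CC(=O)OC(C)(C)C)C([Li])=C.[Li+] | intermediate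
24 | cis-fused bicyclic dilithium dialkoxide (ring-fusion bond C7–C2; C5=C6, C1=C10, C8=C17; not isolated) | [Li+].[Li+].[O-][C@@]12C=C[C@@](C[O-])(C)C[C@@H]1C=C[C@](C)(CC[C@@H](C)CC(=O)OC(C)(C)C)C2=C | intermediate
25 | ring-transposed dipotassium C6=C7 enolate alkoxide (not isolated) | [K+].[K+].[O-]C[C@]1(C)CC=C[C@@H]2[C@H]1C=C([O-])C(=C)[C@@]2(C)CC[C@@H](C)CC(=O)OC(C)(C)C | intermediate
26 | tert-butyl 7,18-bis(trimethylsilyloxy)halima-1,6,8(17)-trien-15-oate | C[Si](C)(C)OC[C@]1(C)CC=C[C@@H]2[C@H]1C=C(O[Si](C)(C)C)C(=C)[C@@]2(C)CC[C@@H](C)CC(=O)OC(C)(C)C | intermediate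
27 | tert-butyl (4R,9S,10S,13R)-18-hydroxy-7-oxohalima-1,5,8(17)-trien-15-oate | OC[C@]1(C)CC=C[C@@H]2C1=CC(=O)C(=C)[C@@]2(C)CC[C@@H](C)CC(=O)OC(C)(C)C | intermediate
28 | tert-butyl (4R,8R,9S,10S,13R)-18-hydroxy-7-oxohalim-5-en-15-oate | OC[C@]1(C)CCC[C@@H]2C1=CC(=O)[C@H](C)[C@@]2(C)CC[C@@H](C)CC(=O)OC(C)(C)C | intermediate
29 | tert-butyl (4R,8R,9S,10S,13R)-18-acetoxy-7-oxohalim-5-en-15-oate | CC(=O)OC[C@]1(C)CCC[C@@H]2C1=CC(=O)[C@H](C)[C@@]2(C)CC[C@@H](C)CC(=O)OC(C)(C)C | intermediate
30 | (4R,8R,9S,10S,13R)-18-acetoxy-7-oxohalim-5-en-15-oic acid (CNP0210381.1) | CC(=O)OC[C@]1(C)CCC[C@@H]2C1=CC(=O)[C@H](C)[C@@]2(C)CC[C@@H](C)CC(=O)O | target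

**Totals.** Total step count: 18. Longest linear sequence: 17 (steps 1–3 and 5–18; step 4 is a one-step side branch).

**Steps most likely to fail**

Step 14. The vinyllithium may be quenched by proton transfer from the acidic C2–H (enolisation) before it adds to the carbonyl, or the sigmatropic shift may stall at the lithium alkoxide stage. The fallback separates the two events and avoids the organolithium. It sets out from 22: CrCl2 with catalytic NiCl2 in DMF at 25 °C should close the temporary ring by a Nozaki–Hiyama–Kishi addition to the ketone and give the cis-fused bicyclic diol F1. KH and 18-crown-6 in THF (0 → 25 °C) then drive the anionic oxy-Cope shift, and Me3SiCl/Et3N traps the enolate. The route is rejoined at 26.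

Step 12. Facial or endo selectivity of the cycloaddition may be poor with the bulky arm on the diene, and the amine-elimination of step 13 may epimerise C2. The fallback changes the diene type and puts the stereocontrol on a catalyst. It sets out from 14: vinylmagnesium bromide gives the vinyl ketone F2, and i-Pr3SiOSO2CF3/Et3N gives the 2-silyloxy triene F3. Methacrolein, activated by (R)-3,3-diphenyl-1-(2-methylphenyl)hexahydropyrrolo[1,2-c][1,3,2]oxazaborole protonated with HN(SO2CF3)2 (CH2Cl2, −78 °C), should give the cycloadduct F4. NaBH4 reduces the aldehyde to the alcohol F5, and a Saegusa–Ito oxidation with Pd(OAc)2 forms the enone under neutral conditions. The route is rejoined at 22.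

Step 5. SN2 attack of the hindered aza-enolate on an unactivated primary iodide may be slow, with loss of facial control at the quaternary centre. The fallback moves the stereocontrol to an enzymatic desymmetrisation. It sets out from 4: alkylation of dimethyl methylmalonate (NaH, DMF) gives the malonate F6. Pig liver esterase (pH 7 buffer) should cleave one diastereotopic ester to the half-ester F7. 1-Chloro-N,N,2-trimethylprop-1-en-1-amine converts F7 into the acid chloride F8, and Me2CuLi (−78 °C) gives the methyl ketone. The route is rejoined at 9.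

**Further compounds**
F1 | step 14 | cis-fused bicyclic diol (neutral form of 24) | O[C@@]12C=C[C@@](CO)(C)C[C@@H]1C=C[C@](C)(CC[C@@H](C)CC(=O)OC(C)(C)C)C2=C
F2 | step 12 | tert-butyl (3R,6S,7Z)-6-(1-bromoethenyl)-3,6-dimethyl-10-oxododeca-7,11-dienoate | C=CC(=O)C/C=C\[C@](C)(CC[C@@H](C)CC(=O)OC(C)(C)C)C(Br)=C
F3 | step 12 | tert-butyl (3R,6S,7Z,9Z)-6-(1-bromoethenyl)-3,6-dimethyl-10-[(triisopropylsilyl)oxy]dodeca-7,9,11-trienoate | C=C/C(O[Si](C(C)C)(C(C)C)C(C)C)=C/C=C\[C@](C)(CC[C@@H](C)CC(=O)OC(C)(C)C)C(Br)=C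
F4 | step 12 | cycloadduct: 5-formyl-5-methyl-2-(triisopropylsilyloxy)cyclohex-2-enyl on C8 of the oct-7-enoate arm (formyl cis to the arm) | O=C[C@]1(C)C[C@H](/C=C\[C@](C)(CC[C@@H](C)CC(=O)OC(C)(C)C)C(Br)=C)C(O[Si](C(C)C)(C(C)C)C(C)C)=CC1
F5 | step 12 | primary alcohol from F4 | OC[C@]1(C)C[C@H](/C=C\[C@](C)(CC[C@@H](C)CC(=O)OC(C)(C)C)C(Br)=C)C(O[Si](C(C)C)(C(C)C)C(C)C)=CC1
F6 | step 5 | dimethyl 2-[(3R)-5-tert-butoxy-3-methyl-5-oxopentyl]-2-methylpropanedioate | COC(=O)C(C)(CC[C@@H](C)CC(=O)OC(C)(C)C)C(=O)OC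
F7 | step 5 | (2R,5R)-7-tert-butoxy-2-(methoxycarbonyl)-2,5-dimethyl-7-oxoheptanoic acid | OC(=O)[C@@](C(=O)OC)(C)CC[C@@H](C)CC(=O)OC(C)(C)C
F8 | step 5 | acid chloride of F7 | ClC(=O)[C@@](C(=O)OC)(C)CC[C@@H](C)CC(=O)OC(C)(C)C
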